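**Retrosynthetic overview**

- Target ⇒ C-12–C-13 bond: asymmetric Morita–Baylis–Hillman coupling of furan-2(5H)-one with a bicyclic C-12 aldehyde. This sets C-12; the butenolide ring is brought in intact.
- Aldehyde ⇒ LiAlH4 reduction (C-3 ketone, C-19 ester, auxiliary released) and acetal hydrolysis of a 3-oxo-19-ester decalin. This sets C-3.
- Key step: Mn(OAc)3/Cu(OAc)2 oxidative radical bicyclization of an acyclic (E,E)-dienyl 2-methyl-3-oxo ester. It forms C-4–C-5, then C-10–C-9: ring A, then ring B, in one cascade. C-4, C-5, C-9, C-10 and the 8(17)-alkene are set together; the absolute sense comes from a (+)-8-phenylmenthyl ester.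
- Acyclic chain ⇒ crossed Claisen condensation (C-3–C-4) onto an ester built by two isopropenyl-addition/Johnson–Claisen cycles from 3,3-dimethoxypropanal.

Assumption: atoms are numbered as in labdanes (C-1 to C-20), the target is read as (12R)-14-deoxy-12-hydroxyandrographolide, and (+)-8-phenylmenthol is a recoverable chiral auxiliary that leaves no atom in the target.

**Route**

Step 1
Reactants: 1 3,3-dimethoxypropanal; 2 isopropenylmagnesium bromide
Product: 3 (±)-5,5-dimethoxy-2-methylpent-1-en-3-ol
Conditions: THF, −78 → 0 °C; then H2O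
Reagents that add atoms: none
Why: Grignard 1,2-addition to the aldehyde at low temperature outruns enolisation and β-elimination of the β,β-dialkoxy aldehyde; the carbinol centre is racemic and is erased in step 2.

Step 2
Reactants: 3 (±)-5,5-dimethoxy-2-methylpent-1-en-3-ol; 4 trimethyl orthoacetate
Product: 5 methyl (4E)-7,7-dimethoxy-4-methylhept-4-enoate
Conditions: 4 (5 equiv, neat), EtCO2H (5 mol%), 110 → 140 °C, MeOH distilled off
Reagents that add atoms: none
Why: Johnson–Claisen rearrangement through a chair transition state with the CH2CH(OMe)2 group equatorial gives the E trisubstituted alkene (expected ≥95:5) and adds two carbons, while the weak acid leaves the acetal intact.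

Step 3
Reactants: 5 methyl (4E)-7,7-dimethoxy-4-methylhept-4-enoate; 2 isopropenylmagnesium bromide
Product: 7 (±)-(6E)-9,9-dimethoxy-2,6-dimethylnona-1,6-dien-3-ol, via heptenal 6 (not isolated)
Conditions: iBu2AlH (1.1 equiv), CH2Cl2, −78 °C; then 2 (3 equiv), −78 → 0 °C; then H2O, aq. KNaC4H4O6
Reagents that add atoms: none
Why: Tandem partial ester reduction and Grignard addition: the aluminium hemiacetal formed at −78 °C releases aldehyde 6 on warming and is trapped at once by the alkenyl Grignard reagent, giving the racemic allylic alcohol whose carbinol centre is erased in step 4.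

Step 4
Reactants: 7 (±)-(6E)-9,9-dimethoxy-2,6-dimethylnona-1,6-dien-3-ol; 4 trimethyl orthoacetate
Product: 8 methyl (4E,8E)-11,11-dimethoxy-4,8-dimethylundeca-4,8-dienoate
Conditions: 4 (5 equiv, neat), EtCO2H (5 mol%), 110 → 140 °C, MeOH distilled off
Reagents that add atoms: none
Why: A second Johnson–Claisen rearrangement sets the second E trisubstituted alkene by the same chair transition state and delivers the full C-1 to C-12 chain as its methyl ester.

Step 5
Reactants: 9 propanoyl chloride
Product: 10 (1S,2R,5S)-5-methyl-2-(2-phenylpropan-2-yl)cyclohexyl propanoate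
Conditions: (+)-8-phenylmenthol (1.0 equiv), NEt3, DMAP (cat.), CH2Cl2, 0 °C → rt
Reagents that add atoms: (+)-8-phenylmenthol, O[C@H]1C[C@@H](C)CC[C@@H]1C(C)(C)c1ccccc1
Why: DMAP-catalysed acylation (nucleophilic acyl substitution) attaches the propanoate to the auxiliary without touching its three stereocentres.

Step 6
Reactants: 10 (1S,2R,5S)-5-methyl-2-(2-phenylpropan-2-yl)cyclohexyl propanoate; 8 methyl (4E,8E)-11,11-dimethoxy-4,8-dimethylundeca-4,8-dienoate
Product: 12 (1S,2R,5S)-5-methyl-2-(2-phenylpropan-2-yl)cyclohexyl (2RS,6E,10E)-13,13-dimethoxy-2,6,10-trimethyl-3-oxotrideca-6,10-dienoate, via lithium enolate 11 (not isolated)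
Conditions: LDA (LiN(iPr)2, commercial solution, 2.3 equiv), 10 (2.2 equiv), THF, −78 °C; then 8 (1.0 equiv), −78 → −20 °C; AcOH quench
Reagents that add atoms: none
Why: Crossed Claisen condensation: the ester enolate acylates the unhindered methyl ester and the second equivalent deprotonates the β-keto ester to drive the reaction; the C-4 centre is a mixture, which is harmless because it becomes a planar radical in step 7.

Step 7
Reactants: 12 (1S,2R,5S)-5-methyl-2-(2-phenylpropan-2-yl)cyclohexyl (2RS,6E,10E)-13,13-dimethoxy-2,6,10-trimethyl-3-oxotrideca-6,10-dienoate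
Product: 13 (1S,2R,5S)-5-methyl-2-(2-phenylpropan-2-yl)cyclohexyl (1S,4aS,5R,8aS)-5-(2,2-dimethoxyethyl)-1,4a-dimethyl-6-methylidene-2-oxodecahydronaphthalene-1-carboxylate
Conditions: Mn(OAc)3·2H2O (2.2 equiv), Cu(OAc)2·H2O (1.0 equiv), degassed MeOH, 25 → 40 °C, N2; chromatography to remove the minor diastereomer and alkene isomers
Reagents that add atoms: none
Why: Mn(OAc)3/Cu(OAc)2 oxidative free-radical polyene cyclization (Snider type): trivalent manganese turns the enol into the planar C-4 radical, which closes ring A (6-endo at C-5) and ring B (6-endo at C-9) through a chair–chair array of the E,E-diene (trans ring fusion, C-9 chain equatorial, ester axial and cis to the C-10 methyl as in podocarpate syntheses), the phenyl ring of the auxiliary shields one face of the radical to fix the absolute sense, and divalent copper oxidises the tertiary C-8 radical through an alkylcopper species to the less substituted 8(17)-alkene.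

Step 8
Reactants: 13 (1S,2R,5S)-5-methyl-2-(2-phenylpropan-2-yl)cyclohexyl (1S,4aS,5R,8aS)-5-(2,2-dimethoxyethyl)-1,4a-dimethyl-6-methylidene-2-oxodecahydronaphthalene-1-carboxylate
Product: 15 2-[(1R,4aS,5R,6R,8aS)-6-hydroxy-5-(hydroxymethyl)-5,8a-dimethyl-2-methylidenedecahydronaphthalen-1-yl]acetaldehyde, via diol acetal 14 (not isolated)
Conditions: LiAlH4 (excess), THF, −78 → 65 °C; NaOH/H2O work-up; then THF/1 M HCl (10:1), 0 °C → rt
Reagents that add atoms: water, O
Why: Hydride reduction followed by acetal hydrolysis: LiAlH4 attacks the C-3 ketone axially from the face opposite the axial C-19 ester and C-20 methyl (equatorial 3-OH, 3R), then cleaves the neopentyl ester to the C-19 alcohol with release of the auxiliary, and dilute aqueous acid frees the C-12 aldehyde without moving the exocyclic alkene.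

Step 9
Reactants: 15 2-[(1R,4aS,5R,6R,8aS)-6-hydroxy-5-(hydroxymethyl)-5,8a-dimethyl-2-methylidenedecahydronaphthalen-1-yl]acetaldehyde; 16 furan-2(5H)-one
Product: 17 3-[(1R)-1-hydroxy-2-[(1R,4aS,5R,6R,8aS)-6-hydroxy-5-(hydroxymethyl)-5,8a-dimethyl-2-methylidenedecahydronaphthalen-1-yl]ethyl]furan-2(5H)-one
Conditions: 16 (3 equiv), PEt3 (1 equiv), 3,3′-bis(3,5-dimethylphenyl)-5,5′,6,6′,7,7′,8,8′-octahydro-1,1′-bi-2-naphthol (20 mol%; its enantiomer chosen for the 12R alcohol), THF, −10 °C
Reagents that add atoms: none
Why: Proposed new method: a phosphine/chiral Brønsted acid co-catalysed asymmetric Morita–Baylis–Hillman reaction extended to a butenolide, in which PEt3 adds to C-14 of 16 to give a phosphonium lactone enolate that attacks the aldehyde inside the hydrogen-bonded chiral diol complex (catalyst control of the C-12 face, C-9 being too remote to interfere), after which proton transfer and loss of PEt3 restore the C-13=C-14 bond; the closest known reactions are the racemic phosphine- or Et2AlI-promoted Baylis–Hillman coupling of furan-2(5H)-one with aliphatic aldehydes and the diol-acid/PEt3 asymmetric version with cyclohexenone.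

**Compound list**

1 | 3,3-dimethoxypropanal | COC(OC)CC=O | starting material
2 | isopropenylmagnesium bromide (prop-1-en-2-ylmagnesium bromide, THF solution) | CC(=C)[Mg]Br | starting material
3 | (±)-5,5-dimethoxy-2-methylpent-1-en-3-ol | CC(=C)C(O)CC(OC)OC | intermediate
4 | trimethyl orthoacetate (1,1,1-trimethoxyethane) | CC(OC)(OC)OC | starting material
5 | methyl (4E)-7,7-dimethoxy-4-methylhept-4-enoate | COC(=O)CC/C(C)=C/CC(OC)OC | intermediate
6 | (4E)-7,7-dimethoxy-4-methylhept-4-enal (held as its aluminium hemiacetal) | O=CCC/C(C)=C/CC(OC)OC | intermediate (not isolated)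
7 | (±)-(6E)-9,9-dimethoxy-2,6-dimethylnona-1,6-dien-3-ol | CC(=C)C(O)CC/C(C)=C/CC(OC)OC | intermediate
8 | methyl (4E,8E)-11,11-dimethoxy-4,8-dimethylundeca-4,8-dienoate | COC(=O)CC/C(C)=C/CC/C(C)=C/CC(OC)OC | intermediate
9 | propanoyl chloride | CCC(Cl)=O | starting material
10 | (1S,2R,5S)-5-methyl-2-(2-phenylpropan-2-yl)cyclohexyl propanoate ((+)-8-phenylmenthyl propanoate) | CCC(=O)O[C@H]1C[C@@H](C)CC[C@@H]1C(C)(C)c1ccccc1 | intermediate
11 | lithium enolate of 10 (enolate geometry immaterial) | [Li]OC(=CC)O[C@H]1C[C@@H](C)CC[C@@H]1C(C)(C)c1ccccc1 | intermediate (not isolated)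
12 | (+)-8-phenylmenthyl (2RS,6E,10E)-13,13-dimethoxy-2,6,10-trimethyl-3-oxotrideca-6,10-dienoate | CC(C(=O)CC/C(C)=C/CC/C(C)=C/CC(OC)OC)C(=O)O[C@H]1C[C@@H](C)CC[C@@H]1C(C)(C)c1ccccc1 | intermediate
13 | (+)-8-phenylmenthyl (1S,4aS,5R,8aS)-5-(2,2-dimethoxyethyl)-1,4a-dimethyl-6-methylidene-2-oxodecahydronaphthalene-1-carboxylate (trans-decalin; ester axial, cis to the angular methyl; side chain equatorial) | C=C1CC[C@@H]2[C@](C)(C(=O)O[C@H]3C[C@@H](C)CC[C@@H]3C(C)(C)c3ccccc3)C(=O)CC[C@@]2(C)[C@@H]1CC(OC)OC | intermediate
14 | (1R,2R,4aS,5R,8aS)-5-(2,2-dimethoxyethyl)-1-(hydroxymethyl)-1,4a-dimethyl-6-methylidenedecahydronaphthalen-2-ol | C=C1CC[C@@H]2[C@](C)(CO)[C@H](O)CC[C@@]2(C)[C@@H]1CC(OC)OC | intermediate (not isolated)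
15 | 2-[(1R,4aS,5R,6R,8aS)-6-hydroxy-5-(hydroxymethyl)-5,8a-dimethyl-2-methylidenedecahydronaphthalen-1-yl]acetaldehyde | C=C1CC[C@@H]2[C@](C)(CO)[C@H](O)CC[C@@]2(C)[C@@H]1CC=O | intermediate
16 | furan-2(5H)-one | O=C1OCC=C1 | starting material
17 | 3-[(1R)-1-hydroxy-2-[(1R,4aS,5R,6R,8aS)-6-hydroxy-5-(hydroxymethyl)-5,8a-dimethyl-2-methylidenedecahydronaphthalen-1-yl]ethyl]furan-2(5H)-one (CNP0270153.1) | C=C1CC[C@@H]2[C@](C)(CO)[C@H](O)CC[C@@]2(C)[C@@H]1C[C@@H](O)C1=CCOC1=O | target

**Step count**

Total steps: 9. Longest linear sequence: 8 (steps 1, 2, 3, 4, 6, 7, 8, 9); step 5 is a one-step side branch.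

**Three steps most likely to fail**

Step 7 (key radical bicyclization). The risks are:
- facial control by the auxiliary below a useful level; the sense is assigned by analogy with the podocarpate series as I recall it, where the antipodal auxiliary gives the antipodal decalin, and should be confirmed on the first run;
- a mixture of 8(17)- and ring-alkene isomers from the copper oxidation;
- capture of the oxidised C-8 centre by an acetal oxygen, or loss of the acetal.

The fallback sets out from 12 and comes back at 13. It replaces the oxidative manganese/copper cascade by a non-oxidative group-transfer radical chain and makes the alkene in a separate step. Selenenylation of 12 (NaH, PhSeCl, THF, 0 °C) gives the α-phenylselanyl keto ester F1. Photolysis or Et3B/O2 initiation in toluene at −20 °C generates the same C-4 radical, which closes both rings and abstracts the phenylselanyl group from a further molecule of F1, giving the 8-(phenylselanyl) decalin F2 as C-8 epimers. Oxidation with H2O2/pyridine and selenoxide syn-elimination toward the methyl group then gives 13.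

Step 9 (asymmetric Baylis–Hillman coupling with the butenolide). The risks are low reactivity of the lactone, butenolide dimerisation, low selectivity at C-12, and interference by the free diol. The fallback sets out from 15 and comes back at 17. It uses an acrylate Baylis–Hillman reaction with known (R) selectivity for aliphatic aldehydes, followed by ring-closing metathesis. β-Isocupreidine (10 mol%) with 1,1,1,3,3,3-hexafluoropropan-2-yl acrylate in DMF at −55 °C gives the (12R) hexafluoroisopropyl ester F3. Allyl alcohol and NEt3 in the same pot convert it into the allyl 2-methylidene-3-hydroxy ester F4. Ring-closing metathesis with the second-generation Hoveyda–Grubbs catalyst in toluene at 80 °C closes the butenolide and gives 17.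

Step 6 (crossed Claisen condensation with a hindered ester enolate). The risks are slow acylation by the simple methyl ester and decomposition of the enolate on warming. The fallback sets out from 8 and comes back at 12. It replaces the acylation by an aldol addition and an oxidation. Reduction of 8 with iBu2AlH at −78 °C gives the dienal F5. Aldol addition of enolate 11 at −78 °C gives the β-hydroxy ester F6 as a diastereomer mixture. Dess–Martin periodinane oxidation then gives 12.

**Further compounds**

F1 | step 7 | (+)-8-phenylmenthyl (6E,10E)-13,13-dimethoxy-2,6,10-trimethyl-3-oxo-2-(phenylselanyl)trideca-6,10-dienoate (C-2 epimers) | CC([Se]c1ccccc1)(C(=O)CC/C(C)=C/CC/C(C)=C/CC(OC)OC)C(=O)O[C@H]1C[C@@H](C)CC[C@@H]1C(C)(C)c1ccccc1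
F2 | step 7 | 8-(phenylselanyl)-8-methyl analogue of 13 (saturated at C-8, both C-8 epimers, other centres as in 13) | CC1([Se]c2ccccc2)CC[C@@H]2[C@](C)(C(=O)O[C@H]3C[C@@H](C)CC[C@@H]3C(C)(C)c3ccccc3)C(=O)CC[C@@]2(C)[C@@H]1CC(OC)OC
F3 | step 9 | 1,1,1,3,3,3-hexafluoropropan-2-yl (3R)-3-hydroxy-4-[(1R,4aS,5R,6R,8aS)-6-hydroxy-5-(hydroxymethyl)-5,8a-dimethyl-2-methylidenedecahydronaphthalen-1-yl]-2-methylidenebutanoate | C=C1CC[C@@H]2[C@](C)(CO)[C@H](O)CC[C@@]2(C)[C@@H]1C[C@@H](O)C(=C)C(=O)OC(C(F)(F)F)C(F)(F)F
F4 | step 9 | prop-2-en-1-yl (3R)-3-hydroxy-4-[(1R,4aS,5R,6R,8aS)-6-hydroxy-5-(hydroxymethyl)-5,8a-dimethyl-2-methylidenedecahydronaphthalen-1-yl]-2-methylidenebutanoate | C=C1CC[C@@H]2[C@](C)(CO)[C@H](O)CC[C@@]2(C)[C@@H]1C[C@@H](O)C(=C)C(=O)OCC=C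
F5 | step 6 | (4E,8E)-11,11-dimethoxy-4,8-dimethylundeca-4,8-dienal | O=CCC/C(C)=C/CC/C(C)=C/CC(OC)OC
F6 | step 6 | (+)-8-phenylmenthyl (6E,10E)-3-hydroxy-13,13-dimethoxy-2,6,10-trimethyltrideca-6,10-dienoate (diastereomer mixture at C-2 and C-3) | CC(C(O)CC/C(C)=C/CC/C(C)=C/CC(OC)OC)C(=O)O[C@H]1C[C@@H](C)CC[C@@H]1C(C)(C)c1ccccc1
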